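**Strategy.** The target is the twofold-symmetric, all-trans tetrahydrofuran (2R,3S,4S,5R). Everything rests on the O1–C2 bond: C2 of the tetrahydrofuran ring is benzylic and para to the free phenolic hydroxyl of aryl ring A, so a C2 methylene can be oxidised to a para-quinone methide that the C5 hydroxyl captures. One operation thereby closes the tetrahydrofuran ring and sets C2 trans to C3. The precursor is an open-chain (1R,2S,3S)-1,4-diarylbutan-1-ol in which ring A is a free phenol, ring B (on C5) a silyl ether and both hydroxymethyl groups are silyl ethers, so that one fluoride treatment after the key step gives the target.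

Key step: step 12

Remarks on the chemistry:
- Atom labels O1 and C2–C5 are those of the tetrahydrofuran ring of the target and are kept for the same atoms in open-chain compounds. Ring A is the aryl group on C2, ring B the aryl group on C5.
- Protecting groups: ring A travels as a benzyl ether (stable to every step before the key step, removed by hydrogenolysis). Ring B is a triisopropylsilyl ether and the primary alcohols are tert-butyldimethylsilyl ethers, so all three fall together at the end.
- The C5 carbinol is not left to an aldol of uncertain selectivity. Both aldol epimers are oxidised to one ketone, which is then reduced under chelation control.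
- Assumption: the (R,R) antipode of Et-DuPHOS is taken to deliver the (S) acid 6. The sense is to be confirmed on lactone 8 before going on, and the (S,S) antipode is used instead if needed.
- Aldehyde 2 is also sold; buying it removes step 1.

**Route**

Step 1
Reactants: 1 syringaldehyde (4-hydroxy-3,5-dimethoxybenzaldehyde)
Product: 2 4-(benzyloxy)-3,5-dimethoxybenzaldehyde
Conditions: BnBr, K2CO3, DMF, rt
Reagents that add atoms: benzyl bromide, BrCc1ccccc1
Why: Williamson ether synthesis on the phenoxide should give a benzyl ether that withstands alkoxide, enolate, hydride and homogeneous Rh/H2 conditions and is cleaved later by hydrogenolysis.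

Step 2
Reactants: 2 4-(benzyloxy)-3,5-dimethoxybenzaldehyde; 3 dimethyl succinate
Product: 5 (E)-4-[4-(benzyloxy)-3,5-dimethoxyphenyl]-3-(methoxycarbonyl)but-3-enoic acid, via paraconate lactone 4 (not isolated)
Conditions: NaOMe, MeOH, reflux; then aq. HCl
Reagents that add atoms: none
Why: Stobbe condensation, in which the succinate enolate adds to the aldehyde, the aldolate lactonises to 4 and base-induced ring opening (E1cB) gives the E half-ester, whose free acid and conjugated ester are thereby told apart for step 4.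

Step 3
Reactants: 5 (E)-4-[4-(benzyloxy)-3,5-dimethoxyphenyl]-3-(methoxycarbonyl)but-3-enoic acid
Product: 6 (S)-3-[4-(benzyloxy)-3,5-dimethoxybenzyl]-4-methoxy-4-oxobutanoic acid
Conditions: H2 (5 bar), [Rh(cod)((R,R)-Et-DuPHOS)]BF4 (0.5 mol%), NaOMe (10 mol%), MeOH, rt
Reagents that add atoms: none
Why: Rhodium–bisphosphine asymmetric hydrogenation of a Stobbe-type itaconate half-ester, in which carboxylate and alkene bind the metal and the chiral ligand selects the alkene face, should set the (S) centre that becomes C3 while the homogeneous catalyst leaves the benzyl ether intact.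

Step 4
Reactants: 6 (S)-3-[4-(benzyloxy)-3,5-dimethoxybenzyl]-4-methoxy-4-oxobutanoic acid
Product: 8 (S)-4-[4-(benzyloxy)-3,5-dimethoxybenzyl]dihydrofuran-2(3H)-one, via hydroxy acid 7 (not isolated)
Conditions: KOH (1 equiv), EtOH; CaCl2, NaBH4, −10 °C to rt; then 2 M HCl, rt
Reagents that add atoms: none
Why: Chemoselective borohydride reduction, in which Ca(BH4)2 formed in the flask reduces the methyl ester but not the potassium carboxylate, followed by acid lactonisation of the γ-hydroxy acid, should give the lactone without touching the stereocenter.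

Step 5
Reactants: 1 syringaldehyde
Product: 9 3,5-dimethoxy-4-[(triisopropylsilyl)oxy]benzaldehyde
Conditions: TIPSCl, imidazole, DMF, rt
Reagents that add atoms: triisopropylsilyl chloride, CC(C)[Si](Cl)(C(C)C)C(C)C
Why: Imidazole-promoted O-silylation of the phenol should give an aryl silyl ether that tolerates the enolate, the hydride reagents and hydrogenolysis and is cleaved by fluoride together with the alkyl silyl ethers.

Step 6
Reactants: 8 (S)-4-[4-(benzyloxy)-3,5-dimethoxybenzyl]dihydrofuran-2(3H)-one; 9 3,5-dimethoxy-4-[(triisopropylsilyl)oxy]benzaldehyde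
Product: 11 (3R,4S)-4-[4-(benzyloxy)-3,5-dimethoxybenzyl]-3-[hydroxy{3,5-dimethoxy-4-[(triisopropylsilyl)oxy]phenyl}methyl]dihydrofuran-2(3H)-one as a mixture of carbinol epimers, via lithium enolate 10 (not isolated)
Conditions: LiN(iPr)2, THF, −78 °C; then 9, −78 °C; sat. aq. NH4Cl
Reagents that add atoms: none
Why: Aldol addition of a lactone lithium enolate, in which the aldehyde approaches the enolate face anti to the β-arylmethyl group and so fixes the trans relation of the lactone substituents (the future C3/C4 relation), while the carbinol centre forms as a mixture that steps 7 and 8 converge.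

Step 7
Reactants: 11 aldol mixture
Product: 12 (3R,4S)-4-[4-(benzyloxy)-3,5-dimethoxybenzyl]-3-{3,5-dimethoxy-4-[(triisopropylsilyl)oxy]benzoyl}dihydrofuran-2(3H)-one
Conditions: Dess–Martin periodinane, CH2Cl2, 0 °C to rt
Reagents that add atoms: none
Why: Dess–Martin oxidation of the benzylic alcohol should turn both carbinol epimers into one β-keto lactone, whose acidic α-centre can only settle in the favoured trans arrangement.

Step 8
Reactants: 12 β-keto lactone
Product: 13 (3R,4S)-4-[4-(benzyloxy)-3,5-dimethoxybenzyl]-3-[(R)-hydroxy{3,5-dimethoxy-4-[(triisopropylsilyl)oxy]phenyl}methyl]dihydrofuran-2(3H)-one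
Conditions: Zn(BH4)2 (Et2O solution), CH2Cl2, −20 °C; then aq. NH4Cl
Reagents that add atoms: none
Why: Chelation-controlled reduction of a β-keto lactone (Cram-chelate model), in which zinc bridges the ketone and lactone carbonyl oxygens and hydride arrives on the chelate face bearing the α-hydrogen, away from lactone carbon C4, should give the syn (R)-carbinol that becomes C5.

Step 9
Reactants: 13 (R)-hydroxy lactone
Product: 14 (1R,2S,3S)-4-[4-(benzyloxy)-3,5-dimethoxyphenyl]-1-{3,5-dimethoxy-4-[(triisopropylsilyl)oxy]phenyl}-2,3-bis(hydroxymethyl)butan-1-ol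
Conditions: LiAlH4, THF, 0 °C; then aq. NaOH work-up
Reagents that add atoms: none
Why: Hydride reduction of the lactone to the 1,4-diol should proceed without touching any stereocenter, the benzyl ether or the hindered aryl silyl ether.

Step 10
Reactants: 14 triol
Product: 15 (1R,2S,3S)-4-[4-(benzyloxy)-3,5-dimethoxyphenyl]-2,3-bis{[(tert-butyldimethylsilyl)oxy]methyl}-1-{3,5-dimethoxy-4-[(triisopropylsilyl)oxy]phenyl}butan-1-ol
Conditions: TBSCl (2.2 equiv), imidazole, CH2Cl2, 0 °C
Reagents that add atoms: tert-butyldimethylsilyl chloride, CC(C)(C)[Si](C)(C)Cl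
Why: Sterically selective silylation should cap the two primary hydroxyls and leave the hindered secondary benzylic one free, which removes the C4 hydroxymethyl as a competing nucleophile for the key step.

Step 11
Reactants: 15 benzyl ether
Product: 16 (1R,2S,3S)-2,3-bis{[(tert-butyldimethylsilyl)oxy]methyl}-1-{3,5-dimethoxy-4-[(triisopropylsilyl)oxy]phenyl}-4-(4-hydroxy-3,5-dimethoxyphenyl)butan-1-ol
Conditions: H2 (1 atm), 10% Pd/C, EtOAc, rt
Reagents that add atoms: none
Why: Catalytic hydrogenolysis of the aryl benzyl ether under neutral conditions should unmask the ring A phenol while the silyl ethers are inert and the benzylic C5 hydroxyl, which needs acid to be cleaved, is retained.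

Step 12
Reactants: 16 phenol (key-step precursor)
Product: 18 4-[(2R,3S,4S,5R)-3,4-bis{[(tert-butyldimethylsilyl)oxy]methyl}-5-{3,5-dimethoxy-4-[(triisopropylsilyl)oxy]phenyl}tetrahydrofuran-2-yl]-2,6-dimethoxyphenol, via quinone methide 17 (not isolated)
Conditions: Ag2O (3 equiv), CH2Cl2, rt, dark
Reagents that add atoms: none
Why: Ag2O takes two electrons and two protons from ring A (the phenolic O–H and one C2–H) to give para-quinone methide 17, and the C5 hydroxyl adds to its exocyclic carbon in a 1,6-addition that restores the aromatic ring and forms O1–C2. The closest known reaction type is the Ag2O oxidation of 4-alkyl-2,6-dimethoxyphenols to quinone methides with intramolecular capture by an alcohol. The tetrahydrofuran ring closes in a 5-exo-trig mode, the oxygen on C5 attacking C2 while the C2=C(aryl) bond stays outside the new ring. The new C2 centre is controlled by C3: with C3–H eclipsing the quinone methide plane to minimise allylic 1,3-strain, the tethered oxygen arrives on the face that places ring A trans to the C3 silyloxymethyl group, and reversible capture lets a 2,3-cis ether drain toward the all-trans isomer. The step needs selectivity between the two aryl rings and among the oxygen nucleophiles: only ring A carries a free phenol (ring B is a silyl ether and its carbinol is not oxidised by Ag2O), and both primary hydroxyls are silylated, so the C4 hydroxymethyl cannot close the isomeric five-membered ether. The neutral medium disfavours attack of ring B on C2 (six-membered carbocycle) and tautomerisation to the styrene.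

Step 13
Reactants: 18 protected tetrahydrofuran
Product: 19 [(2R,3S,4S,5R)-2,5-bis(4-hydroxy-3,5-dimethoxyphenyl)tetrahydrofuran-3,4-diyl]dimethanol (target)
Conditions: Bu4NF, AcOH, THF, 0 °C to rt
Reagents that add atoms: none
Why: Fluoride-induced desilylation should cleave the two primary silyl ethers and the aryl silyl ether in one operation, the acetic acid buffer protecting the electron-rich phenols from base-promoted air oxidation, with no stereocenter affected.

**Compound list**

1 | syringaldehyde (4-hydroxy-3,5-dimethoxybenzaldehyde) | COc1cc(C=O)cc(OC)c1O | starting material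
2 | 4-(benzyloxy)-3,5-dimethoxybenzaldehyde | COc1cc(C=O)cc(OC)c1OCc1ccccc1 | intermediate
3 | dimethyl succinate | COC(=O)CCC(=O)OC | starting material
4 | methyl 2-[4-(benzyloxy)-3,5-dimethoxyphenyl]-5-oxotetrahydrofuran-3-carboxylate (paraconate lactone, stereoisomer mixture) | COC(=O)C1CC(=O)OC1c1cc(OC)c(OCc2ccccc2)c(OC)c1 | intermediate (not isolated)
5 | (E)-4-[4-(benzyloxy)-3,5-dimethoxyphenyl]-3-(methoxycarbonyl)but-3-enoic acid | COC(=O)/C(CC(=O)O)=C/c1cc(OC)c(OCc2ccccc2)c(OC)c1 | intermediate
6 | (S)-3-[4-(benzyloxy)-3,5-dimethoxybenzyl]-4-methoxy-4-oxobutanoic acid | COC(=O)[C@H](CC(=O)O)Cc1cc(OC)c(OCc2ccccc2)c(OC)c1 | intermediate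
7 | (S)-4-[4-(benzyloxy)-3,5-dimethoxyphenyl]-3-(hydroxymethyl)butanoic acid | OC[C@H](CC(=O)O)Cc1cc(OC)c(OCc2ccccc2)c(OC)c1 | intermediate (not isolated)
8 | (S)-4-[4-(benzyloxy)-3,5-dimethoxybenzyl]dihydrofuran-2(3H)-one | O=C1C[C@H](Cc2cc(OC)c(OCc3ccccc3)c(OC)c2)CO1 | intermediate
9 | 3,5-dimethoxy-4-[(triisopropylsilyl)oxy]benzaldehyde | COc1cc(C=O)cc(OC)c1O[Si](C(C)C)(C(C)C)C(C)C | intermediate
10 | lithium enolate of lactone 8 | [Li+].[O-]C1=C[C@H](Cc2cc(OC)c(OCc3ccccc3)c(OC)c2)CO1 | intermediate (not isolated)
11 | (3R,4S)-4-[4-(benzyloxy)-3,5-dimethoxybenzyl]-3-[hydroxy{3,5-dimethoxy-4-[(triisopropylsilyl)oxy]phenyl}methyl]dihydrofuran-2(3H)-one, both carbinol epimers | OC(c1cc(OC)c(O[Si](C(C)C)(C(C)C)C(C)C)c(OC)c1)[C@@H]1C(=O)OC[C@H]1Cc1cc(OC)c(OCc2ccccc2)c(OC)c1 | intermediate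
12 | (3R,4S)-4-[4-(benzyloxy)-3,5-dimethoxybenzyl]-3-{3,5-dimethoxy-4-[(triisopropylsilyl)oxy]benzoyl}dihydrofuran-2(3H)-one | O=C(c1cc(OC)c(O[Si](C(C)C)(C(C)C)C(C)C)c(OC)c1)[C@@H]1C(=O)OC[C@H]1Cc1cc(OC)c(OCc2ccccc2)c(OC)c1 | intermediate
13 | (3R,4S)-4-[4-(benzyloxy)-3,5-dimethoxybenzyl]-3-[(R)-hydroxy{3,5-dimethoxy-4-[(triisopropylsilyl)oxy]phenyl}methyl]dihydrofuran-2(3H)-one | O[C@@H](c1cc(OC)c(O[Si](C(C)C)(C(C)C)C(C)C)c(OC)c1)[C@@H]1C(=O)OC[C@H]1Cc1cc(OC)c(OCc2ccccc2)c(OC)c1 | intermediate
14 | (1R,2S,3S)-4-[4-(benzyloxy)-3,5-dimethoxyphenyl]-1-{3,5-dimethoxy-4-[(triisopropylsilyl)oxy]phenyl}-2,3-bis(hydroxymethyl)butan-1-ol | O[C@@H](c1cc(OC)c(O[Si](C(C)C)(C(C)C)C(C)C)c(OC)c1)[C@H](CO)[C@@H](CO)Cc1cc(OC)c(OCc2ccccc2)c(OC)c1 | intermediate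
15 | (1R,2S,3S)-4-[4-(benzyloxy)-3,5-dimethoxyphenyl]-2,3-bis{[(tert-butyldimethylsilyl)oxy]methyl}-1-{3,5-dimethoxy-4-[(triisopropylsilyl)oxy]phenyl}butan-1-ol | O[C@@H](c1cc(OC)c(O[Si](C(C)C)(C(C)C)C(C)C)c(OC)c1)[C@H](CO[Si](C)(C)C(C)(C)C)[C@@H](CO[Si](C)(C)C(C)(C)C)Cc1cc(OC)c(OCc2ccccc2)c(OC)c1 | intermediate
16 | (1R,2S,3S)-2,3-bis{[(tert-butyldimethylsilyl)oxy]methyl}-1-{3,5-dimethoxy-4-[(triisopropylsilyl)oxy]phenyl}-4-(4-hydroxy-3,5-dimethoxyphenyl)butan-1-ol (key-step precursor) | O[C@@H](c1cc(OC)c(O[Si](C(C)C)(C(C)C)C(C)C)c(OC)c1)[C@H](CO[Si](C)(C)C(C)(C)C)[C@@H](CO[Si](C)(C)C(C)(C)C)Cc1cc(OC)c(O)c(OC)c1 | intermediate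
17 | para-quinone methide of 16 (2,6-dimethoxy-4-alkylidenecyclohexa-2,5-dien-1-one, exocyclic carbon = C2) | O[C@@H](c1cc(OC)c(O[Si](C(C)C)(C(C)C)C(C)C)c(OC)c1)[C@H](CO[Si](C)(C)C(C)(C)C)[C@@H](CO[Si](C)(C)C(C)(C)C)C=C1C=C(OC)C(=O)C(OC)=C1 | intermediate (not isolated)
18 | 4-[(2R,3S,4S,5R)-3,4-bis{[(tert-butyldimethylsilyl)oxy]methyl}-5-{3,5-dimethoxy-4-[(triisopropylsilyl)oxy]phenyl}tetrahydrofuran-2-yl]-2,6-dimethoxyphenol (key-step product) | COc1cc([C@@H]2O[C@@H](c3cc(OC)c(O[Si](C(C)C)(C(C)C)C(C)C)c(OC)c3)[C@H](CO[Si](C)(C)C(C)(C)C)[C@H]2CO[Si](C)(C)C(C)(C)C)cc(OC)c1O | intermediate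
19 | [(2R,3S,4S,5R)-2,5-bis(4-hydroxy-3,5-dimethoxyphenyl)tetrahydrofuran-3,4-diyl]dimethanol | COc1cc([C@@H]2O[C@@H](c3cc(OC)c(O)c(OC)c3)[C@H](CO)[C@H]2CO)cc(OC)c1O | target

**Step count and risk**

Total step count: 13. Longest linear sequence: 12 steps (steps 1–4 and 6–13); step 5 is a one-step branch from syringaldehyde.

Steps most likely to fail:

1. Step 12 (key step). The quinone methide may be lost to tautomerisation to the styrene or to intermolecular coupling before the hindered secondary hydroxyl adds, or the closure may show poor facial selectivity at C2. The fallback separates oxidation from ring closure; it sets out from 16 and comes back at 18. The oxidation is run with Ag2O in CH2Cl2/MeOH so that the large excess of methanol intercepts the quinone methide. This should give the benzylic methyl ether (1R,2S,3S,4RS)-2,3-bis{[(tert-butyldimethylsilyl)oxy]methyl}-1-{3,5-dimethoxy-4-[(triisopropylsilyl)oxy]phenyl}-4-(4-hydroxy-3,5-dimethoxyphenyl)-4-methoxybutan-1-ol F1 as a pair of C2 epimers, both of which are usable. Catalytic camphorsulfonic acid in CH2Cl2 over 4 Å molecular sieves at 0 °C then ionises the para-hydroxybenzyl ether, and the C5 hydroxyl closes the ring by an SN1 etherification. Because that closure is reversible, both epimers should converge on the all-trans ether 18.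

2. Step 8. Hydride delivery may show poor facial selectivity if the zinc chelate does not dominate. The fallback moves stereocontrol from the substrate to the catalyst; it sets out from 12 and comes back at 13 without any new compound. Ketone 12 is reduced by asymmetric transfer hydrogenation with RuCl(p-cymene)[(R,R)-TsDPEN] in HCO2H/Et3N. The outer-sphere hydride and proton transfer of this catalyst antipode gives the (R) alcohol from aryl alkyl ketones, and the amine medium lets the α-centre stay or settle trans.

3. Step 3. Alkene face selection in the hydrogenation may be insufficient or inverted, which would erode or invert C3 and with it every later centre. The fallback replaces the catalyst by a chiral auxiliary; it sets out from 2 and comes back at 8.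
   Aldehyde 2 is reduced (NaBH4, MeOH) to [4-(benzyloxy)-3,5-dimethoxyphenyl]methanol F2, which PBr3 in Et2O at 0 °C converts into 4-(benzyloxy)-3,5-dimethoxybenzyl bromide F3. The succinate imide (S)-4-benzyl-3-(4-tert-butoxy-4-oxobutanoyl)oxazolidin-2-one F4 is made from (S)-4-benzyl-2-oxazolidinone and 4-tert-butoxy-4-oxobutanoic acid (PivCl, Et3N, LiCl).
   F4 is deprotonated with NaN(SiMe3)2 in THF at −78 °C and alkylated with F3 on the enolate face away from the auxiliary benzyl group (Evans alkylation). This should give (S)-4-benzyl-3-{(S)-2-[4-(benzyloxy)-3,5-dimethoxybenzyl]-4-tert-butoxy-4-oxobutanoyl}oxazolidin-2-one F5. LiBH4 removes the auxiliary reductively to give tert-butyl (S)-4-[4-(benzyloxy)-3,5-dimethoxyphenyl]-3-(hydroxymethyl)butanoate F6, and trifluoroacetic acid in CH2Cl2 closes it to lactone 8.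

**Further compounds**

F1 | step 12 | (1R,2S,3S,4RS)-2,3-bis{[(tert-butyldimethylsilyl)oxy]methyl}-1-{3,5-dimethoxy-4-[(triisopropylsilyl)oxy]phenyl}-4-(4-hydroxy-3,5-dimethoxyphenyl)-4-methoxybutan-1-ol | O[C@@H](c1cc(OC)c(O[Si](C(C)C)(C(C)C)C(C)C)c(OC)c1)[C@H](CO[Si](C)(C)C(C)(C)C)[C@@H](CO[Si](C)(C)C(C)(C)C)C(OC)c1cc(OC)c(O)c(OC)c1
F0 | step 8 | none | none
F2 | step 3 | [4-(benzyloxy)-3,5-dimethoxyphenyl]methanol | COc1cc(CO)cc(OC)c1OCc1ccccc1
F3 | step 3 | 4-(benzyloxy)-3,5-dimethoxybenzyl bromide | COc1cc(CBr)cc(OC)c1OCc1ccccc1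
F4 | step 3 | (S)-4-benzyl-3-(4-tert-butoxy-4-oxobutanoyl)oxazolidin-2-one | CC(C)(C)OC(=O)CCC(=O)N1[C@@H](Cc2ccccc2)COC1=O
F5 | step 3 | (S)-4-benzyl-3-{(S)-2-[4-(benzyloxy)-3,5-dimethoxybenzyl]-4-tert-butoxy-4-oxobutanoyl}oxazolidin-2-one | CC(C)(C)OC(=O)C[C@H](Cc1cc(OC)c(OCc2ccccc2)c(OC)c1)C(=O)N1[C@@H](Cc2ccccc2)COC1=O
F6 | step 3 | tert-butyl (S)-4-[4-(benzyloxy)-3,5-dimethoxyphenyl]-3-(hydroxymethyl)butanoate | CC(C)(C)OC(=O)C[C@@H](CO)Cc1cc(OC)c(OCc2ccccc2)c(OC)c1
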